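Without the side chain on ring A, the oxolane core (O1, C2–C5) with aryl rings A and B is a mirror-symmetric 2,3-trans-3,4-cis-4,5-trans dimer of a 4-propenylphenol; the key step exploits this hidden symmetry. Everything rests on cutting C3–C4, O1–C2 and O1–C5 together: anodic oxidation joins the beta-carbons of two alkenes and one water molecule bridges both benzylic carbons, creating the ring, three bonds and four stereocentres in one operation. The precursor is simply the O-methyl ether of the monomer, commercial (E)-anethole, used twice. The meso product is then desymmetrised enzymatically, brominated on ring A, coupled with a ring-C alkenylboronate and hydrogenated under iridium catalyst control.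

Key step: step 1

Labels: O1, C2 (R, bears ring A), C3 (R), C4 (S), C5 (S, bears ring B). Ring C is the phenol ring at the end of the side chain, whose stereocentre is R.

Choice of enzyme: the lipase is selected by trial to cleave the acetate of the ring on the (R)-configured benzylic carbon C2. Alternatively, a lipase selected for the other arm and used in the acylating direction on the free meso bisphenol F4 gives the same compound 8.

Assumption on the catalyst: the (S)-configured ligand is taken to give the (R)-centre, by analogy with the reduction of (E)-1,2-diphenylpropene to the (R)-alkane. This is to be confirmed on that model, and the (R)-ligand is equally available.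

Step 1
Reactants: 1 (E)-anethole (two molecules); 2 water
Product: 5 meso-(2R,3R,4S,5S)-2,5-bis(4-methoxyphenyl)-3,4-dimethyloxolane (2,3-trans-3,4-cis-4,5-trans), via erythro beta-beta dimer dication 3 (not isolated), via kinetic oxolane diastereomer mixture 4 (not isolated)
Conditions: graphite anode, Pt cathode, undivided cell, constant current, about 1.1 F per mol of 1, LiClO4 (0.1 M), 2,6-lutidine (0.1 equiv), MeCN–H2O 19:1, 1 at 0.4 M, 10 °C; crude 4, then CF3CO2H (10 mol%), CH2Cl2, rt; chromatography, crystallisation
Reagents that add atoms: water (compound 2), O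
Why: Removal of one electron at the anode converts 1 into a radical cation that is attacked at its beta-carbon by the beta-carbon of a second, neutral molecule of 1 (C3–C4), and loss of a second electron leaves the two benzylic carbons as 4-methoxybenzyl cations, drawn as dication 3 although water may already have trapped one end before the second electron leaves. Water then binds to C2 and the resulting benzylic alcohol closes the oxolane by 5-exo-trig attack on the O-methylated quinone-methide form of C5, while the released protons are reduced to H2 at the cathode. The closest known reaction type is the anodic (or chemical one-electron) tail-to-tail dimerisation of 4-alkoxystyrenes and 4-propenylanisoles in moist acetonitrile, which gives 2,5-diaryltetrahydrofurans. C3 and C4 are fixed in the C–C coupling, where the acyclic partners offer no bias, so erythro and threo dimers must both be expected and only the erythro (3,4-cis) series is of use. C2 and C5 are placed under thermodynamic control, since catalytic CF3CO2H reversibly ionises the 4-methoxybenzylic C–O bonds (too mild to deprotonate C3 or C4) and drives the three 3,4-cis isomers to the one in which each aryl group is trans to the neighbouring methyl, so that mixture 4 collapses to meso 5 and the racemic all-trans isomer, which chromatography and crystallisation should separate. The step needs beta–beta regioselectivity, secured by the O-methyl group that rules out phenoxyl-type C–O and ortho-C coupling and places the positive charge at the benzylic carbons, and it needs chemoselectivity for 1 over 5, secured by the lower oxidation potential of the conjugated alkene and by limiting the charge passed.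

Step 2
Reactants: 5 meso-2,5-bis(4-methoxyphenyl)-3,4-dimethyloxolane
Product: 7 meso-[(2R,3R,4S,5S)-3,4-dimethyloxolane-2,5-diyl]di-4,1-phenylene diacetate, via dilithium bis-phenolate 6 (not isolated)
Conditions: LiPPh2 (commercial 0.5 M solution in THF, 4 equiv), THF, reflux; 0 °C, then Ac2O (8 equiv), 0 °C to rt
Reagents that add atoms: acetic anhydride, CC(=O)OC(C)=O
Why: Aryl methyl ether cleavage by SN2 attack of the soft diphenylphosphide anion on the O-methyl carbons runs without acid at the reflux temperature of THF, so the acid-labile bis-benzylic ether and its four stereocentres stay untouched, and O-acylation of bis-phenolate 6 in the same flask should deliver the easily purified, still meso diacetate 7.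

Step 3
Reactants: 7 meso diacetate
Product: 8 4-[(2S,3S,4R,5R)-5-(4-hydroxyphenyl)-3,4-dimethyloxolan-2-yl]phenyl acetate (free phenol on ring A at C2, acetate on ring B at C5)
Conditions: immobilised lipase (picked from a panel to give 8), n-BuOH (4 equiv), MTBE–toluene, 35 °C, followed by HPLC on a chiral phase, enzyme filtered off at the conversion of best ee
Reagents that add atoms: none
Why: Lipase-catalysed alcoholysis of one enantiotopic ester (enzymatic desymmetrisation of a meso diester, a reaction type established for aryl acetates and for bis-phenol diesters with remote prochirality) should remove a single acetyl group because the two binding modes place the distal aryl arm and the C3/C4 methyl face in mirror-image regions of the chiral pocket, and because the minor enantiomer of 8 still carries the fast-reacting acetate and is consumed preferentially, the ee of 8 should rise with conversion; no stereocentre is made or broken, and the step only decides that C2 (R) carries the free phenol ring A.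

Step 4
Reactants: 8 monoacetate
Product: 9 4-[(2S,3S,4R,5R)-5-(3-bromo-4-hydroxyphenyl)-3,4-dimethyloxolan-2-yl]phenyl acetate
Conditions: NBS (1.0 equiv), MeCN, −20 °C to 0 °C, dark, run directly after step 3
Reagents that add atoms: N-bromosuccinimide, O=C1CCC(=O)N1Br
Why: In this electrophilic aromatic substitution the free phenol ring A is far more activated than the acetoxy ring B and its para position is blocked by C2, so one equivalent of NBS should brominate one of the two equivalent positions ortho to OH, which stores the desymmetrisation in a C–Br bond that acyl scrambling can no longer erase.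

Step 5
Reactants: 10 4-iodophenol
Product: 11 tert-butyl(4-iodophenoxy)dimethylsilane
Conditions: TBSCl (1.1 equiv), imidazole (1.5 equiv), CH2Cl2, rt
Reagents that add atoms: tert-butyldimethylsilyl chloride, CC(C)(C)[Si](C)(C)Cl
Why: Standard O-silylation masks the acidic phenol, which would otherwise quench the catalytic alkoxide needed in step 7.

Step 6
Reactants: 11 tert-butyl(4-iodophenoxy)dimethylsilane; 12 propyne
Product: 13 tert-butyldimethyl[4-(prop-1-yn-1-yl)phenoxy]silane
Conditions: PdCl2(PPh3)2 (2 mol%), CuI (4 mol%), Et3N, THF, propyne (3 equiv), sealed vessel, rt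
Reagents that add atoms: none
Why: Sonogashira coupling of an aryl iodide with a terminal alkyne proceeds at room temperature, where the aryl silyl ether is stable towards triethylamine.

Step 7
Reactants: 13 tert-butyldimethyl[4-(prop-1-yn-1-yl)phenoxy]silane
Product: 14 (Z)-tert-butyldimethyl{4-[2-(4,4,5,5-tetramethyl-1,3,2-dioxaborolan-2-yl)prop-1-en-1-yl]phenoxy}silane (aryl and methyl cis, boron trans to aryl)
Conditions: CuCl (5 mol%), P(p-tolyl)3 (6 mol%), NaOtBu (6 mol%), B2pin2 (1.1 equiv), MeOH (2 equiv), THF, rt
Reagents that add atoms: bis(pinacolato)diboron, CC1(C)OB(OC1(C)C)B1OC(C)(C)C(C)(C)O1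
Why: In this copper-catalysed formal hydroboration (borylcupration then protonation) the Cu–Bpin species adds syn across the 1-arylpropyne with copper at the aryl-bearing carbon and boron at the methyl-bearing carbon, and methanol protonates the alkenylcopper with retention, which fixes the geometry needed for an E alkene after coupling.

Step 8
Reactants: 9 ring-A bromide; 14 ring-C alkenylboronate (1.3 equiv)
Product: 16 4-[(2R,3R,4S,5S)-5-(4-acetoxyphenyl)-3,4-dimethyloxolan-2-yl]-2-[(E)-1-(4-acetoxyphenyl)prop-1-en-2-yl]phenyl acetate, via triphenol alkene 15 (not isolated)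
Conditions: Pd(OAc)2 (3 mol%), SPhos (6 mol%), Cs2CO3 (6 equiv), DMF–H2O 10:1, 70 °C, argon; work-up at pH 6; crude 15, then Ac2O, pyridine, DMAP (cat.), rt
Reagents that add atoms: acetic anhydride, CC(=O)OC(C)=O
Why: Suzuki–Miyaura coupling proceeds with retention of alkene geometry and should give the E trisubstituted alkene (rings A and C trans), the aqueous carbonate medium, itself a standard reagent for cleaving aryl silyl ethers and aryl acetates, strips both now superfluous groups to give 15, and peracetylation of the crude triphenol should give one uniform, CH2Cl2-soluble triacetate whose electron-poorer rings A and B resist ionisation at C2 and C5 in the next step.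

Step 9
Reactants: 16 triacetate alkene
Product: 17 4-[(2R,3R,4S,5S)-5-(4-acetoxyphenyl)-3,4-dimethyloxolan-2-yl]-2-[(2R)-1-(4-acetoxyphenyl)propan-2-yl]phenyl acetate
Conditions: [Ir(cod)(L)]BArF (1–2 mol%; L = (S)-4-tert-butyl-2-[2-(di-o-tolylphosphino)phenyl]-4,5-dihydrooxazole, BArF = tetrakis[3,5-bis(trifluoromethyl)phenyl]borate), H2 (50 bar), CH2Cl2, rt
Reagents that add atoms: none
Why: Iridium N,P-catalysed asymmetric hydrogenation of an unfunctionalised (E)-1,2-diarylpropene, the benchmark substrate class of these catalysts, selects the alkene face through the catalyst, which keeps the vinylic hydrogen in its hindered quadrant, so syn delivery of H2 to the geometrically pure E alkene should set the side-chain centre as R independently of the remote core, while aryl acetates and the oxolane are inert.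

Step 10
Reactants: 17 triacetate
Product: 18 4-[(2R,3R,4S,5S)-5-(4-hydroxyphenyl)-3,4-dimethyloxolan-2-yl]-2-[(2R)-1-(4-hydroxyphenyl)propan-2-yl]phenol (target)
Conditions: pyrrolidine (6 equiv), THF, 0 °C to rt, argon; wash at pH 6
Reagents that add atoms: none
Why: Aminolysis of the three aryl acetates by pyrrolidine is fast at room temperature and needs neither acid nor strong base, so the 4-hydroxybenzylic C–O bonds at C2 and C5 and all five stereocentres should be preserved.

Compound list
1 | (E)-anethole | C/C=C/c1ccc(OC)cc1 | starting material
2 | water | O | starting material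
3 | erythro beta-beta dimer dication (meso-2,3-dimethyl-1,4-bis(4-methoxyphenyl)butane-1,4-diylium) | COc1ccc([CH+][C@@H](C)[C@@H](C)[CH+]c2ccc(OC)cc2)cc1 | intermediate (not isolated)
4 | 2,5-bis(4-methoxyphenyl)-3,4-dimethyloxolane, kinetic mixture of diastereomers | CC1C(C)C(c2ccc(OC)cc2)OC1c1ccc(OC)cc1 | intermediate (not isolated)
5 | meso-(2R,3R,4S,5S)-2,5-bis(4-methoxyphenyl)-3,4-dimethyloxolane | C[C@@H]1[C@H](C)[C@@H](c2ccc(OC)cc2)O[C@H]1c1ccc(OC)cc1 | intermediate
6 | dilithium 4,4'-[(2R,3R,4S,5S)-3,4-dimethyloxolane-2,5-diyl]diphenolate (meso) | [Li+].[Li+].C[C@@H]1[C@H](C)[C@@H](c2ccc([O-])cc2)O[C@H]1c1ccc([O-])cc1 | intermediate (not isolated)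
7 | meso-[(2R,3R,4S,5S)-3,4-dimethyloxolane-2,5-diyl]di-4,1-phenylene diacetate | C[C@@H]1[C@H](C)[C@@H](c2ccc(OC(C)=O)cc2)O[C@H]1c1ccc(OC(C)=O)cc1 | intermediate
8 | 4-[(2S,3S,4R,5R)-5-(4-hydroxyphenyl)-3,4-dimethyloxolan-2-yl]phenyl acetate | C[C@@H]1[C@H](C)[C@@H](c2ccc(OC(C)=O)cc2)O[C@H]1c1ccc(O)cc1 | intermediate
9 | 4-[(2S,3S,4R,5R)-5-(3-bromo-4-hydroxyphenyl)-3,4-dimethyloxolan-2-yl]phenyl acetate | C[C@@H]1[C@H](C)[C@@H](c2ccc(OC(C)=O)cc2)O[C@H]1c1ccc(O)c(Br)c1 | intermediate
10 | 4-iodophenol | Oc1ccc(I)cc1 | starting material
11 | tert-butyl(4-iodophenoxy)dimethylsilane | CC(C)(C)[Si](C)(C)Oc1ccc(I)cc1 | intermediate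
12 | propyne | CC#C | starting material
13 | tert-butyldimethyl[4-(prop-1-yn-1-yl)phenoxy]silane | CC#Cc1ccc(O[Si](C)(C)C(C)(C)C)cc1 | intermediate
14 | (Z)-tert-butyldimethyl{4-[2-(4,4,5,5-tetramethyl-1,3,2-dioxaborolan-2-yl)prop-1-en-1-yl]phenoxy}silane | C/C(B1OC(C)(C)C(C)(C)O1)=C\c1ccc(O[Si](C)(C)C(C)(C)C)cc1 | intermediate
15 | 4-[(2R,3R,4S,5S)-5-(4-hydroxyphenyl)-3,4-dimethyloxolan-2-yl]-2-[(E)-1-(4-hydroxyphenyl)prop-1-en-2-yl]phenol | C[C@@H]1[C@H](C)[C@@H](c2ccc(O)cc2)O[C@H]1c1ccc(O)c(/C(C)=C/c2ccc(O)cc2)c1 | intermediate (not isolated)
16 | triacetate of 15 | C[C@@H]1[C@H](C)[C@@H](c2ccc(OC(C)=O)cc2)O[C@H]1c1ccc(OC(C)=O)c(/C(C)=C/c2ccc(OC(C)=O)cc2)c1 | intermediate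
17 | triacetate of the target, side chain (R) | C[C@@H]1[C@H](C)[C@@H](c2ccc(OC(C)=O)cc2)O[C@H]1c1ccc(OC(C)=O)c([C@H](C)Cc2ccc(OC(C)=O)cc2)c1 | intermediate
18 | 4-[(2R,3R,4S,5S)-5-(4-hydroxyphenyl)-3,4-dimethyloxolan-2-yl]-2-[(2R)-1-(4-hydroxyphenyl)propan-2-yl]phenol | C[C@@H]1[C@H](C)[C@@H](c2ccc(O)cc2)O[C@H]1c1ccc(O)c([C@H](C)Cc2ccc(O)cc2)c1 | target

Total step count: 10. Longest linear sequence: 7 (steps 1, 2, 3, 4, 8, 9, 10). Steps 5–7 form the convergent ring-C branch.

Steps most likely to fail

Step 1. The C3–C4 coupling may run mainly through the anti, head-to-head approach that leads to the threo (3,4-trans) series. Trapping of the monomer radical cation by water may also compete with dimerisation. Either process would leave too little of the erythro series.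

The fallback keeps the electrolysis but gives up its stereochemical outcome. It sets out from the whole diastereomer mixture 4. Dehydrogenation with DDQ (2.2 equiv, 1,4-dioxane, 80 °C) converts every isomer into the achiral 2,5-bis(4-methoxyphenyl)-3,4-dimethylfuran F1. Heterogeneous hydrogenation (H2, 3 bar, Rh/Al2O3, EtOAc, rt, stopped after two equivalents) then adds all hydrogen to one face and gives the all-cis oxolane F2, in which the methyl groups are necessarily cis. Catalytic CF3CO2H in CH2Cl2 epimerises C2 and C5 to the trans,cis,trans isomer, and the sequence comes back to the route at 5.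

Step 3. The enzyme may discriminate poorly between the two remote enantiotopic acetates, or turn over the bulky substrate too slowly.

The fallback replaces catalysis by resolution with full recycling and sets out from 7:
- One equivalent of pyrrolidine in THF removes one acetyl group without selectivity.
- This gives 8 together with the enantiomeric monoacetate F3, beside unchanged 7 and the free meso bisphenol F4.
- Preparative supercritical-fluid chromatography on an amylose tris(3,5-dimethylphenylcarbamate) phase isolates 8.
- F3 and F4 are re-acetylated (Ac2O, pyridine) to the achiral 7 and returned to the process.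
- The fallback comes back to the route at 8.

Step 9. The ortho-acetoxy aryl group is twisted out of the alkene plane and its carbonyl oxygen may bind to iridium. This may cause slow hydrogen uptake or poor facial selectivity.

The fallback gives up catalyst control and sets out from 16. Hydrogenation with the achiral, more active [Ir(cod)(PCy3)(py)]PF6 (H2, CH2Cl2, rt) gives 17 together with the side-chain (S)-epimer F5. Because the core is already a single enantiomer, the two are diastereomers. They are separated by preparative HPLC, and the fallback comes back to the route at 17. The same separation also removes material that stems from any minor core enantiomer left by step 3.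

Further compounds
F1 | step 1 | 2,5-bis(4-methoxyphenyl)-3,4-dimethylfuran | Cc1c(C)c(-c2ccc(OC)cc2)oc1-c1ccc(OC)cc1
F2 | step 1 | meso all-cis-(2S,3R,4S,5R)-2,5-bis(4-methoxyphenyl)-3,4-dimethyloxolane | C[C@@H]1[C@H](C)[C@H](c2ccc(OC)cc2)O[C@@H]1c1ccc(OC)cc1
F3 | step 3 | 4-[(2R,3R,4S,5S)-5-(4-hydroxyphenyl)-3,4-dimethyloxolan-2-yl]phenyl acetate (enantiomer of 8) | C[C@H]1[C@@H](C)[C@H](c2ccc(OC(C)=O)cc2)O[C@@H]1c1ccc(O)cc1
F4 | step 3 | meso-4,4'-[(2R,3R,4S,5S)-3,4-dimethyloxolane-2,5-diyl]diphenol | C[C@@H]1[C@H](C)[C@@H](c2ccc(O)cc2)O[C@H]1c1ccc(O)cc1
F5 | step 9 | side-chain (S)-epimer of 17 | C[C@@H]1[C@H](C)[C@@H](c2ccc(OC(C)=O)cc2)O[C@H]1c1ccc(OC(C)=O)c([C@@H](C)Cc2ccc(OC(C)=O)cc2)c1
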